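Fragransin B1 is a meso tetrahydrofuran: both aryl groups (C2, C5) lie on one face, both methyl groups (C3, C4) on the other. The ring is cut at O1–C5 and C2–C3, so that O1–C2(aryl) is O-benzylsyringaldehyde and C3–C4(CH3)–C5(aryl) is a donor–acceptor cyclopropane whose C3 gem-diester masks the C3 methyl. One Lewis-acid (3+2) annulation forms both bonds, the oxolane ring and the C2 and C5 stereocentres. It exploits the ionisable benzylic C5–C3 bond and the 2,5-cis-diaryl pattern. Because C5 is attacked with inversion, the precursor carries aryl and methyl cis on the cyclopropane, which gives the 4,5-trans relation directly.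

Key step: step 5

Assumption: the target SMILES describes the achiral meso isomer (2,5-cis, 3,4-cis, 2,3-trans, 4,5-trans), so chiral intermediates are made as racemates and each SMILES shows one enantiomer.

Step 1
Reactants: 1 syringaldehyde
Product: 2 4-(benzyloxy)-3,5-dimethoxybenzaldehyde
Conditions: BnBr, K2CO3, DMF, 60 °C
Reagents that add atoms: benzyl bromide, BrCc1ccccc1
Why: Williamson ether synthesis, in which the phenoxide formed by K2CO3 displaces bromide from the benzylic halide while the aldehyde stays inert.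

Step 2
Reactants: 2 4-(benzyloxy)-3,5-dimethoxybenzaldehyde
Product: 3 2-(benzyloxy)-1,3-dimethoxy-5-[(1Z)-prop-1-en-1-yl]benzene
Conditions: EtPPh3Br, NaHMDS, THF, −78 °C → rt
Reagents that add atoms: ethyltriphenylphosphonium bromide, CC[P+](c1ccccc1)(c1ccccc1)c1ccccc1.[Br-]
Why: A lithium-free Wittig olefination of an aromatic aldehyde with a non-stabilised ylide runs under kinetic control through the cis-oxaphosphetane and should give mainly the Z-alkene, with any E-isomer removable on AgNO3-doped silica.

Step 3
Reactants: 4 dimethyl malonate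
Product: 5 dimethyl 2-diazopropanedioate (dimethyl diazomalonate)
Conditions: 4-AcNHC6H4SO2N3, Et3N, MeCN, 0 °C → rt
Reagents that add atoms: 4-acetamidobenzenesulfonyl azide, CC(=O)Nc1ccc(cc1)S(=O)(=O)N=[N+]=[N-]
Why: Regitz diazo transfer, in which the malonate enolate attacks the terminal azide nitrogen and the triazene collapses to the diazo compound and the sulfonamide.

Step 4
Reactants: 3 2-(benzyloxy)-1,3-dimethoxy-5-[(1Z)-prop-1-en-1-yl]benzene; 5 dimethyl diazomalonate
Product: 6 dimethyl (±)-cis-2-[4-(benzyloxy)-3,5-dimethoxyphenyl]-3-methylcyclopropane-1,1-dicarboxylate (aryl and methyl on the same face, 2S*,3S*)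
Conditions: Rh2(esp)2 (1 mol %; esp = α,α,α′,α′-tetramethyl-1,3-benzenedipropanoate), CH2Cl2, slow addition of 5, 0 °C → rt
Reagents that add atoms: none
Why: Dirhodium-carbenoid cyclopropanation is a concerted, stereospecific syn addition, so the Z-geometry of 3 becomes the cis aryl/methyl relation of the two new stereocentres, and cis-1,2-disubstituted styrenes are among the better internal alkenes for malonate carbenoids.

Step 5
Reactants: 6 dimethyl (±)-cis-2-[4-(benzyloxy)-3,5-dimethoxyphenyl]-3-methylcyclopropane-1,1-dicarboxylate; 2 4-(benzyloxy)-3,5-dimethoxybenzaldehyde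
Product: 7 dimethyl (±)-2,5-cis-bis[4-(benzyloxy)-3,5-dimethoxyphenyl]-4-methyltetrahydrofuran-3,3-dicarboxylate (both aryls on one face, C4 methyl on the opposite face)
Conditions: Sn(OTf)2 (10 mol %), 2 (3 equiv), 4 Å MS, CH2Cl2, −20 → 0 °C, quench on consumption of 6
Reagents that add atoms: none
Why: Sn(OTf)2 (divalent tin) chelates the two ester carbonyls of 6 and polarises the strained C3–C5 bond, the carbonyl oxygen of the electron-rich aldehyde 2 attacks benzylic C5 from the rear in an SN2-like opening of the tight ion pair (O1–C5), and the tin malonate enolate then adds to the resulting oxocarbenium carbon (C2–C3). This is the established Lewis-acid (3+2) annulation of 2-arylcyclopropane-1,1-diesters with aldehydes, which is also known for cyclopropanes that carry a further substituent at the third ring carbon. The single ring, the tetrahydrofuran, closes by an aldol-type 5-(enolexo)-endo-trig attack on the cationic C2=O1 unit through an envelope transition state. C5 is set by inversion of the cyclopropane stereocentre while C4 is untouched, so cis aryl/methyl in 6 becomes 4,5-trans in 7, and C2 is set by the envelope in which the aryl of the E-oxocarbenium ion and the C5 aryl are both pseudo-equatorial, giving 2,5-cis. The step needs capture of 6 to outrun its Lewis-acid cis-to-trans isomerisation and needs the adduct not to reopen, which excess nucleophilic aldehyde, low temperature, low catalyst loading and an early quench serve, while the 4-benzyloxy group, twisted out of conjugation by its two ortho methoxy neighbours, keeps the aryl donor from supporting a free cation. In addition all three ring substituents of 7 sit pseudo-equatorial, so the stereospecific pathway and the thermodynamic preference at C5 point to the same product.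

Step 6
Reactants: 7 dimethyl (±)-2,5-cis-bis[4-(benzyloxy)-3,5-dimethoxyphenyl]-4-methyltetrahydrofuran-3,3-dicarboxylate
Product: 9 methyl (±)-2,5-cis-bis[4-(benzyloxy)-3,5-dimethoxyphenyl]-4-methyltetrahydrofuran-3-carboxylate with ester and C4 methyl both on the face opposite the aryls, via 2,3-cis monoester 8 (not isolated)
Conditions: LiCl, H2O, DMSO, 150 °C; crude product then NaOMe (0.3 equiv), MeOH–THF, 60 °C
Reagents that add atoms: none
Why: Krapcho dealkoxycarbonylation (chloride attacks an ester methyl, CO2 leaves and the ester enolate is protonated, expected mainly from the methyl-bearing face to give 8) is followed by methoxide-mediated enolate equilibration, which should move the C3 ester away from the bulky C2 aryl and the 1,3-related C5 aryl onto the face of the smaller C4 methyl and so sets C3 under thermodynamic control.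

Step 7
Reactants: 9 methyl (±)-2,5-cis-diaryl-4-methyltetrahydrofuran-3-carboxylate (2,3-trans, 3,4-cis)
Product: 10 (±)-{2,5-cis-bis[4-(benzyloxy)-3,5-dimethoxyphenyl]-4-methyltetrahydrofuran-3-yl}methanol (CH2OH cis to C4 methyl, trans to the aryls)
Conditions: LiAlH4, THF, 0 °C → rt
Reagents that add atoms: none
Why: Standard LiAlH4 ester reduction, which touches neither the benzyl and methyl ethers nor any stereocentre.

Step 8
Reactants: 10 (±)-{2,5-cis-diaryl-4-methyltetrahydrofuran-3-yl}methanol
Product: 11 (±)-{2,5-cis-bis[4-(benzyloxy)-3,5-dimethoxyphenyl]-4-methyltetrahydrofuran-3-yl}methyl 4-methylbenzenesulfonate (same relative configuration as 10)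
Conditions: TsCl, Et3N, DMAP (cat.), CH2Cl2, 0 °C → rt
Reagents that add atoms: 4-toluenesulfonyl chloride, Cc1ccc(cc1)S(=O)(=O)Cl
Why: DMAP-catalysed O-sulfonylation of a primary alcohol takes place at oxygen only and leaves all four stereocentres untouched.

Step 9
Reactants: 11 (±)-{2,5-cis-diaryl-4-methyltetrahydrofuran-3-yl}methyl 4-methylbenzenesulfonate
Product: 12 meso-2,5-bis[4-(benzyloxy)-3,5-dimethoxyphenyl]-3,4-dimethyltetrahydrofuran (aryls on one face, methyls on the other)
Conditions: LiEt3BH, THF, 0 °C → rt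
Reagents that add atoms: none
Why: SN2 hydride displacement of a primary tosylate by the highly nucleophilic triethylborohydride is the standard reduction of a β-branched CH2OTs group to methyl and occurs at the exocyclic carbon, so the ring configuration is kept.

Step 10
Reactants: 12 meso-2,5-bis[4-(benzyloxy)-3,5-dimethoxyphenyl]-3,4-dimethyltetrahydrofuran
Product: 13 fragransin B1, meso-4,4′-[(2R,3R,4S,5S)-3,4-dimethyloxolane-2,5-diyl]bis(2,6-dimethoxyphenol)
Conditions: H2 (1 atm), Pd/C, EtOAc–MeOH, rt
Reagents that add atoms: none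
Why: Catalytic hydrogenolysis cleaves the two unhindered aryl benzyl ethers much faster than the hindered secondary benzylic C–O bonds of the ring, so stopping after uptake of two equivalents should deliver the bisphenol with all stereocentres intact.

Compound list
1 | syringaldehyde (4-hydroxy-3,5-dimethoxybenzaldehyde) | COc1cc(C=O)cc(OC)c1O | starting material
2 | 4-(benzyloxy)-3,5-dimethoxybenzaldehyde | COc1cc(C=O)cc(OC)c1OCc1ccccc1 | intermediate
3 | 2-(benzyloxy)-1,3-dimethoxy-5-[(1Z)-prop-1-en-1-yl]benzene | C/C=C\c1cc(OC)c(OCc2ccccc2)c(OC)c1 | intermediate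
4 | dimethyl malonate | COC(=O)CC(=O)OC | starting material
5 | dimethyl diazomalonate | COC(=O)C(=[N+]=[N-])C(=O)OC | intermediate
6 | dimethyl (±)-cis-2-[4-(benzyloxy)-3,5-dimethoxyphenyl]-3-methylcyclopropane-1,1-dicarboxylate | COC(=O)C1(C(=O)OC)[C@@H](C)[C@H]1c2cc(OC)c(OCc3ccccc3)c(OC)c2 | intermediate
7 | dimethyl (±)-2,5-cis-bis[4-(benzyloxy)-3,5-dimethoxyphenyl]-4-methyltetrahydrofuran-3,3-dicarboxylate, C4 methyl trans to both aryls | COc1cc([C@H]2O[C@@H](c3cc(OC)c(OCc4ccccc4)c(OC)c3)[C@H](C)C2(C(=O)OC)C(=O)OC)cc(OC)c1OCc1ccccc1 | intermediate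
8 | methyl (±)-2,5-cis-diaryl-4-methyltetrahydrofuran-3-carboxylate, ester cis to the aryls (2,3-cis, 3,4-trans), kinetic epimer | COc1cc([C@H]2O[C@@H](c3cc(OC)c(OCc4ccccc4)c(OC)c3)[C@H](C)[C@H]2C(=O)OC)cc(OC)c1OCc1ccccc1 | intermediate
9 | methyl (±)-2,5-cis-diaryl-4-methyltetrahydrofuran-3-carboxylate, ester trans to the aryls (2,3-trans, 3,4-cis) | COc1cc([C@H]2O[C@@H](c3cc(OC)c(OCc4ccccc4)c(OC)c3)[C@H](C)[C@@H]2C(=O)OC)cc(OC)c1OCc1ccccc1 | intermediate
10 | (±)-{2,5-cis-bis[4-(benzyloxy)-3,5-dimethoxyphenyl]-4-methyltetrahydrofuran-3-yl}methanol (2,3-trans, 3,4-cis) | COc1cc([C@H]2O[C@@H](c3cc(OC)c(OCc4ccccc4)c(OC)c3)[C@H](C)[C@@H]2CO)cc(OC)c1OCc1ccccc1 | intermediate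
11 | tosylate of 10 | COc1cc([C@H]2O[C@@H](c3cc(OC)c(OCc4ccccc4)c(OC)c3)[C@H](C)[C@@H]2COS(=O)(=O)c5ccc(C)cc5)cc(OC)c1OCc1ccccc1 | intermediate
12 | meso-2,5-bis[4-(benzyloxy)-3,5-dimethoxyphenyl]-3,4-dimethyltetrahydrofuran (2,3-trans, 3,4-cis, 4,5-trans) | COc1cc([C@H]2O[C@@H](c3cc(OC)c(OCc4ccccc4)c(OC)c3)[C@H](C)[C@@H]2C)cc(OC)c1OCc1ccccc1 | intermediate
13 | fragransin B1 | COc1cc([C@H]2O[C@@H](c3cc(OC)c(O)c(OC)c3)[C@H](C)[C@@H]2C)cc(OC)c1O | target

Total step count: 10. Longest linear sequence: 9 (steps 1, 2, 4, 5, 6, 7, 8, 9, 10). Step 3 is a one-step side branch, and 2 serves both halves.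

Steps most likely to fail

1. Step 5.
- What may go wrong: the cyclopropane may ionise before the aldehyde captures it, so that cis-to-trans isomerisation and loss of the inversion pathway erode the C4/C5 relation. Reversible reopening of the adduct may erode the 2,5-cis relation. The opened zwitterion may also alkylate the electron-rich arenes.
- Fallback (sets out from 2, comes back at 12): the ring is closed from an acyclic chain in which the cis-dimethyl unit is fixed first. EtMgBr addition to 2 gives 1-[4-(benzyloxy)-3,5-dimethoxyphenyl]propan-1-ol F1, and MnO2 oxidation gives 1-[4-(benzyloxy)-3,5-dimethoxyphenyl]propan-1-one F2. Oxidative homocoupling of its lithium enolate (LDA, then CuCl2, THF–DMF) gives the 1,4-diketone. The meso isomer, meso-1,4-bis[4-(benzyloxy)-3,5-dimethoxyphenyl]-2,3-dimethylbutane-1,4-dione F3, is taken by crystallisation while the other isomer is re-equilibrated with base. LiAlH4 reduction gives 1,4-bis[4-(benzyloxy)-3,5-dimethoxyphenyl]-2,3-dimethylbutane-1,4-diol F4. Reversible cyclodehydration through the benzylic cation (catalytic TsOH, CH2Cl2) should then place each aryl trans to its neighbouring methyl and give 12.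

2. Step 6.
- What may go wrong: the thermodynamic bias between the two C3 epimers rests on an aryl versus a methyl neighbour and may be too small. Prolonged base treatment may also open the ring by β-elimination of O1.
- Fallback (sets out from 7, comes back at 11): C3 is set by steric differentiation of the two diastereotopic groups, followed by a stereoretentive C–C cleavage. LiAlH4 reduces both esters of 7 to {2,5-cis-diaryl-4-methyltetrahydrofuran-3,3-diyl}dimethanol F5. One equivalent of TsCl in pyridine at 0 °C should sulfonylate the less hindered hydroxymethyl group, the one trans to the C2 aryl, to give the 3-(hydroxymethyl)-3-(tosyloxymethyl) compound F6. Swern oxidation gives the non-enolisable 3-formyl-3-(tosyloxymethyl) compound F7. Tsuji–Wilkinson decarbonylation with stoichiometric RhCl(PPh3)3 (toluene, reflux) then replaces CHO by H with retention and gives 11.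

3. Step 4.
- What may go wrong: carbene transfer to the internal alkene may be slow, so that carbene dimerisation and attack on the electron-rich arenes compete. A stepwise zwitterionic addition, or E-alkene carried over from step 2, may leak the cis geometry.
- Fallback (sets out from 2, comes back at 6): the cis relation is made by syn hydrogenation of a cyclopropene, independent of any alkene geometry. Corey–Fuchs olefination of 2 (CBr4, PPh3, CH2Cl2) gives 2-(benzyloxy)-5-(2,2-dibromoethenyl)-1,3-dimethoxybenzene F8. n-BuLi followed by MeI gives 2-(benzyloxy)-1,3-dimethoxy-5-(prop-1-yn-1-yl)benzene F9. Rh2(OAc)4-catalysed cyclopropenation with 5 gives dimethyl 2-[4-(benzyloxy)-3,5-dimethoxyphenyl]-3-methylcycloprop-2-ene-1,1-dicarboxylate F10. Diimide (2-nitrobenzenesulfonohydrazide, Et3N, CH2Cl2, rt) adds both hydrogens to one face of the strained alkene and gives 6 without touching the benzyl ether.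

Further compounds
F1 | step 5 | 1-[4-(benzyloxy)-3,5-dimethoxyphenyl]propan-1-ol | CCC(O)c1cc(OC)c(OCc2ccccc2)c(OC)c1
F2 | step 5 | 1-[4-(benzyloxy)-3,5-dimethoxyphenyl]propan-1-one | CCC(=O)c1cc(OC)c(OCc2ccccc2)c(OC)c1
F3 | step 5 | meso-1,4-bis[4-(benzyloxy)-3,5-dimethoxyphenyl]-2,3-dimethylbutane-1,4-dione | COc1cc(cc(OC)c1OCc1ccccc1)C(=O)[C@@H](C)[C@@H](C)C(=O)c1cc(OC)c(OCc2ccccc2)c(OC)c1
F4 | step 5 | 1,4-bis[4-(benzyloxy)-3,5-dimethoxyphenyl]-2,3-dimethylbutane-1,4-diol (meso-type dimethyl unit, carbinol centres mixed) | COc1cc(cc(OC)c1OCc1ccccc1)C(O)[C@@H](C)[C@@H](C)C(O)c1cc(OC)c(OCc2ccccc2)c(OC)c1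
F5 | step 6 | (±)-{2,5-cis-bis[4-(benzyloxy)-3,5-dimethoxyphenyl]-4-methyltetrahydrofuran-3,3-diyl}dimethanol | COc1cc([C@H]2O[C@@H](c3cc(OC)c(OCc4ccccc4)c(OC)c3)[C@H](C)C2(CO)CO)cc(OC)c1OCc1ccccc1
F6 | step 6 | (±)-[2,5-cis-diaryl-3-(hydroxymethyl)-4-methyltetrahydrofuran-3-yl]methyl 4-methylbenzenesulfonate, CH2OTs cis to C4 methyl | COc1cc([C@H]2O[C@@H](c3cc(OC)c(OCc4ccccc4)c(OC)c3)[C@H](C)[C@]2(CO)COS(=O)(=O)c5ccc(C)cc5)cc(OC)c1OCc1ccccc1
F7 | step 6 | (±)-(2,5-cis-diaryl-3-formyl-4-methyltetrahydrofuran-3-yl)methyl 4-methylbenzenesulfonate, CHO cis to the aryls | COc1cc([C@H]2O[C@@H](c3cc(OC)c(OCc4ccccc4)c(OC)c3)[C@H](C)[C@]2(C=O)COS(=O)(=O)c5ccc(C)cc5)cc(OC)c1OCc1ccccc1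
F8 | step 4 | 2-(benzyloxy)-5-(2,2-dibromoethenyl)-1,3-dimethoxybenzene | BrC(Br)=Cc1cc(OC)c(OCc2ccccc2)c(OC)c1
F9 | step 4 | 2-(benzyloxy)-1,3-dimethoxy-5-(prop-1-yn-1-yl)benzene | CC#Cc1cc(OC)c(OCc2ccccc2)c(OC)c1
F10 | step 4 | dimethyl 2-[4-(benzyloxy)-3,5-dimethoxyphenyl]-3-methylcycloprop-2-ene-1,1-dicarboxylate | COC(=O)C1(C(=O)OC)C(C)=C1c1cc(OC)c(OCc2ccccc2)c(OC)c1
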